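**Retrosynthetic overview**
1. Last step: chelation-controlled cleavage of the 5-O-methyl ether. The prenyl group, the 7-OMe group and both stereocentres are already in place.
2. Ring C (the C2–C3 bond and both stereocentres) comes from an enantioselective, acid-catalysed O-to-C 1,2-shift. It contracts a racemic seven-membered 2-aryl-1,3-benzodioxepin-5-one to the six-membered 3-hydroxychroman-4-one.
3. The seven-membered acetal comes from the ring A ketol ArC(O)CH2OH (free phenol next to the prenyl group) and vanillin.
4. The ketol comes from resorcinol by O-methylation, C–H borylation/oxidation, ortho-prenylation with prenol, then ortho-formylation and hydroxymethylation with formaldehyde. Vanillin comes from catechol and glyoxylic acid.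
5. Ring order: rings A and B are bought as benzene rings. The seven-membered acetal ring is closed first and then contracted to ring C.

Assumption: the enantiomer of the phosphoric acid is taken to be the one that gives the (2R,3R) series; the sense of induction must be checked on the first run. (prenyl = 3-methylbut-2-en-1-yl)

**Step 1**
Reactants: 1 resorcinol
Product: 2 1,3-dimethoxybenzene
Conditions: MeI (2.5 equiv), K2CO3, acetone, reflux
Reagents that add atoms: iodomethane, CI
Why: Williamson ether synthesis methylates both phenoxides, and the symmetric diether leaves one sterically open C–H (C5) for the next step.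

**Step 2**
Reactants: 2 1,3-dimethoxybenzene
Product: 4 3,5-dimethoxyphenol, via aryl pinacol boronate 3 (not isolated)
Conditions: [Ir(OMe)(cod)]2 (1 mol %), dtbpy (2 mol %), B2pin2, THF, 80 °C; then Oxone (2KHSO5·KHSO4·K2SO4), acetone–H2O, rt
Reagents that add atoms: bis(pinacolato)diboron, CC1(C)OB(OC1(C)C)B2OC(C)(C)C(C)(C)O2 (boron of 3 only); potassium peroxymonosulfate, [K+].[O-]S(=O)(=O)OO (the phenol oxygen)
Why: Sterically governed iridium-catalysed aromatic C–H borylation reaches only the position meta to both methoxy groups, and oxidation of the boronate in the same flask gives the phenol (one-pot borylation/oxidation).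

**Step 3**
Reactants: 4 3,5-dimethoxyphenol; 5 prenol (3-methylbut-2-en-1-ol)
Product: 6 3,5-dimethoxy-2-prenylphenol
Conditions: acidic Al2O3, ClCH2CH2Cl, reflux (4 in slight excess)
Reagents that add atoms: none
Why: In this surface-templated Friedel–Crafts allylation the phenol and the allylic alcohol are co-adsorbed, so the prenyl unit goes ortho to the OH; the two ortho sites are equivalent by symmetry, and excess 4 suppresses double prenylation.

**Step 4**
Reactants: 6 3,5-dimethoxy-2-prenylphenol; 7 formaldehyde (as paraformaldehyde)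
Product: 8 2-hydroxy-4,6-dimethoxy-3-prenylbenzaldehyde
Conditions: MgCl2, Et3N, (CH2O)n, MeCN, reflux; then 1 M HCl
Reagents that add atoms: none
Why: In the Casnati–Skattebøl ortho-formylation the magnesium phenoxide directs formaldehyde to the only free ortho carbon and a second formaldehyde accepts the hydride, under non-acidic conditions that spare the prenyl group.

**Step 5**
Reactants: 8 2-hydroxy-4,6-dimethoxy-3-prenylbenzaldehyde; 7 formaldehyde (as paraformaldehyde)
Product: 9 2-hydroxy-1-(2-hydroxy-4,6-dimethoxy-3-prenylphenyl)ethan-1-one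
Conditions: (CH2O)n, 3-ethylbenzothiazolium bromide (20 mol %), iPr2NEt (20 mol %), THF, 60 °C
Reagents that add atoms: none
Why: In this carbene-catalysed crossed benzoin reaction (hydroxymethylation of an aldehyde) the Breslow intermediate of 8 adds to the far more electrophilic formaldehyde and gives the primary α-ketol without acid or oxidant.

**Step 6**
Reactants: 10 catechol
Product: 11 guaiacol (2-methoxyphenol)
Conditions: MeI (1.0 equiv), K2CO3 (1.0 equiv), acetone, reflux; distillation
Reagents that add atoms: iodomethane, CI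
Why: This is a statistical Williamson mono-methylation, and guaiacol is separated from catechol and veratrole by distillation.

**Step 7**
Reactants: 11 guaiacol; 12 glyoxylic acid
Product: 14 vanillin, via vanillylmandelic acid 13 (not isolated)
Conditions: NaOH, H2O, 30 °C; then air, CuSO4 (5 mol %), NaOH, 95 °C; H2SO4 to pH 3
Reagents that add atoms: none
Why: Para-selective hydroxyalkylation of the phenolate by glyoxylate, followed by copper-catalysed aerobic oxidative decarboxylation, is the established guaiacol-to-vanillin sequence.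

**Step 8**
Reactants: 9 2-hydroxy-1-(2-hydroxy-4,6-dimethoxy-3-prenylphenyl)ethan-1-one; 14 vanillin
Product: 16 rac-2-(4-hydroxy-3-methoxyphenyl)-6,8-dimethoxy-9-prenyl-4H-1,3-benzodioxepin-5-one, via vanillin dimethyl acetal 15 (not isolated)
Conditions: 14, HC(OMe)3 (1.05 equiv), PPTS (10 mol %), CH2Cl2, rt; then 9, 5 Å MS, rt; Et3N quench, Et3N-deactivated silica
Reagents that add atoms: trimethyl orthoformate, COC(OC)OC (methoxy groups of 15 only)
Why: This is a benzylidene-type transacetalisation driven by sieve uptake of methanol; only the phenol next to the prenyl group is free, which fixes the later 8-prenyl regiochemistry, and PPTS at rt ionises acetals but does not enolise the ketone, so the acetal (racemic at C2) can be isolated.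

**Step 9**
Reactants: 16 rac-2-(4-hydroxy-3-methoxyphenyl)-6,8-dimethoxy-9-prenyl-4H-1,3-benzodioxepin-5-one
Product: 18 (2R,3R)-3-hydroxy-2-(4-hydroxy-3-methoxyphenyl)-5,7-dimethoxy-8-prenyl-2,3-dihydrochromen-4-one, via para-quinone methide enediol 17 (not isolated)
Conditions: 3,3'-bis(2,4,6-triisopropylphenyl)-1,1'-binaphthyl-2,2'-diyl hydrogen phosphate [TRIP] (10 mol %, enantiomer chosen for the configuration of 18), 5 Å MS, toluene (0.02 M), 40 °C
Reagents that add atoms: none
Why: Proposed new method: an enantioconvergent, Brønsted-acid-catalysed O-to-C 1,2-shift that contracts the seven-membered acetal to ring C; the acid protonates O3, the C2–O3 bond ionises with push from the 4-hydroxy-3-methoxyphenyl group to the achiral para-quinone methide, the bifunctional phosphate enolises the released α-hydroxy ketone to its enediol (17), and C3 attacks C2 in a six-membered closure inside the hydrogen-bonded chiral pocket, so both enantiomers of 16 converge on one face (C2 = R), while C3 ends trans (R) through the diequatorial half-chair and, if needed, acid-mediated enediol epimerisation; recapture through oxygen only regenerates 16, whereas C–C bond formation is irreversible; the process is stepwise and ionic, and the closest known reaction types are the Petasis–Ferrier rearrangement and its phosphoric-acid-catalysed aza variant (1,3 O-to-C shifts), the [1,2]-Wittig rearrangement of acetals, and phosphoric-acid-catalysed additions of enols to para-quinone methides.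

**Step 10**
Reactants: 18 (2R,3R)-3-hydroxy-2-(4-hydroxy-3-methoxyphenyl)-5,7-dimethoxy-8-prenyl-2,3-dihydrochromen-4-one
Product: 19 (2R,3R)-3,5-dihydroxy-2-(4-hydroxy-3-methoxyphenyl)-7-methoxy-8-prenyl-2,3-dihydrochromen-4-one (target)
Conditions: MgI2·OEt2 (4 equiv), THF, 60 °C; then 1 M HCl
Reagents that add atoms: none
Why: In this chelation-controlled aryl methyl ether cleavage magnesium bridges C4=O and the 5-OMe oxygen and iodide removes that methyl group by SN2; the 7-OMe and 3'-OMe groups lack the chelate, the prenyl group has no free ortho OH to cyclise onto, and no base is present, so the thermodynamically preferred trans stereocentres are kept.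

**Compound list**
1 | resorcinol | Oc1cccc(O)c1 | starting material
2 | 1,3-dimethoxybenzene | COc1cccc(OC)c1 | intermediate
3 | 2-(3,5-dimethoxyphenyl)-4,4,5,5-tetramethyl-1,3,2-dioxaborolane | COc1cc(OC)cc(c1)B2OC(C)(C)C(C)(C)O2 | intermediate (not isolated)
4 | 3,5-dimethoxyphenol | COc1cc(O)cc(OC)c1 | intermediate
5 | prenol (3-methylbut-2-en-1-ol) | CC(C)=CCO | starting material
6 | 3,5-dimethoxy-2-prenylphenol | COc1cc(O)c(CC=C(C)C)c(OC)c1 | intermediate
7 | formaldehyde (used as paraformaldehyde) | C=O | starting material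
8 | 2-hydroxy-4,6-dimethoxy-3-prenylbenzaldehyde | COc1cc(OC)c(C=O)c(O)c1CC=C(C)C | intermediate
9 | 2-hydroxy-1-(2-hydroxy-4,6-dimethoxy-3-prenylphenyl)ethan-1-one | COc1cc(OC)c(C(=O)CO)c(O)c1CC=C(C)C | intermediate
10 | catechol | Oc1ccccc1O | starting material
11 | guaiacol | COc1ccccc1O | intermediate
12 | glyoxylic acid | O=CC(=O)O | starting material
13 | vanillylmandelic acid (racemic) | COc1cc(C(O)C(=O)O)ccc1O | intermediate (not isolated)
14 | vanillin | COc1cc(C=O)ccc1O | intermediate
15 | vanillin dimethyl acetal | COc1cc(C(OC)OC)ccc1O | intermediate (not isolated)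
16 | rac-2-(4-hydroxy-3-methoxyphenyl)-6,8-dimethoxy-9-prenyl-4H-1,3-benzodioxepin-5-one | COc1cc(C2OCC(=O)c3c(OC)cc(OC)c(CC=C(C)C)c3O2)ccc1O | intermediate
17 | 4-{[2-(1,2-dihydroxyethenyl)-3,5-dimethoxy-6-prenylphenoxy]methylidene}-2-methoxycyclohexa-2,5-dien-1-one | COC1=CC(=COc2c(CC=C(C)C)c(OC)cc(OC)c2C(O)=CO)C=CC1=O | intermediate (not isolated)
18 | (2R,3R)-3-hydroxy-2-(4-hydroxy-3-methoxyphenyl)-5,7-dimethoxy-8-prenyl-2,3-dihydrochromen-4-one | COc1cc([C@H]2Oc3c(CC=C(C)C)c(OC)cc(OC)c3C(=O)[C@@H]2O)ccc1O | intermediate
19 | (2R,3R)-3,5-dihydroxy-2-(4-hydroxy-3-methoxyphenyl)-7-methoxy-8-prenyl-2,3-dihydrochromen-4-one | COc1cc([C@H]2Oc3c(CC=C(C)C)c(OC)cc(O)c3C(=O)[C@@H]2O)ccc1O | target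

**Total steps:** 10. **Longest linear sequence:** 8 (steps 1–5 and 8–10).

**Steps most likely to fail**

*Step 9 (the new ring contraction).* Enolisation of the released ketol may be too slow, the acetal may only hydrolyse, or the ee may be low or erode through reversible C2–O1 ionisation.
- The fallback uses known chemistry: Juliá–Colonna epoxidation of a chalcone, then acid-induced epoxide cyclisation. It sets out from 8 and 14 and comes back at 18.
- MeMgBr (2.2 equiv, THF, 0 °C) adds to 8 to give 1-(2-hydroxy-4,6-dimethoxy-3-prenylphenyl)ethanol F1.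
- MnO2 (CH2Cl2) oxidises this to 2'-hydroxy-4',6'-dimethoxy-3'-prenylacetophenone F2.
- NaH/MOMCl (DMF, 0 °C) then gives 4',6'-dimethoxy-2'-(methoxymethoxy)-3'-prenylacetophenone F3.
- In parallel, 14 with MOMCl/iPr2NEt gives 3-methoxy-4-(methoxymethoxy)benzaldehyde F4.
- Claisen–Schmidt condensation of the two (KOH, EtOH) gives (E)-3,4',6'-trimethoxy-4,2'-bis(methoxymethoxy)-3'-prenylchalcone F5.
- Nucleophilic epoxidation (poly-L-leucine, urea–H2O2, DBU, THF) leaves the prenyl alkene untouched and gives (αR,βS)-3,4',6'-trimethoxy-4,2'-bis(methoxymethoxy)-3'-prenylchalcone epoxide F6.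
- HCl in MeOH (40 °C) removes both methoxymethyl groups. The freed 2'-phenol opens the epoxide at the benzylic carbon with inversion and delivers trans-(2R,3R)-18.

*Step 5 (hydroxymethylation).* The aldehyde is electron-rich, flanked on both sides and hydrogen-bonded, and the free phenol may quench the carbene.
- The fallback uses a hydroxymethyl anion equivalent followed by selective oxidation. It sets out from 8 and comes back at 9.
- iPrOMe2SiCH2MgCl (3 equiv, THF, 0 °C) adds to 8 to give 2-(isopropoxydimethylsilyl)-1-(2-hydroxy-4,6-dimethoxy-3-prenylphenyl)ethanol F7.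
- Tamao oxidation (H2O2, KF, KHCO3, THF–MeOH) gives 1-(2-hydroxy-4,6-dimethoxy-3-prenylphenyl)ethane-1,2-diol F8.
- MnO2 (CH2Cl2) oxidises only the benzylic alcohol and gives 9.

*Step 8 (seven-membered mixed aryl/alkyl acetal).* The phenol is hindered and hydrogen-bonded to the ketone, so the equilibrium may be poor.
- The fallback replaces equilibrium transacetalisation with irreversible silyl-transfer acetalisation under kinetic control. It sets out from 9 and 14 and comes back at 16.
- TMSCl/Et3N (CH2Cl2) converts 9 into 1-[4,6-dimethoxy-3-prenyl-2-(trimethylsilyloxy)phenyl]-2-(trimethylsilyloxy)ethanone F9, and 14 into 3-methoxy-4-(trimethylsilyloxy)benzaldehyde F10.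
- TMSOTf (5 mol %, CH2Cl2, −78 °C) joins the two to give rac-6,8-dimethoxy-2-[3-methoxy-4-(trimethylsilyloxy)phenyl]-9-prenyl-4H-1,3-benzodioxepin-5-one F11.
- K2CO3 in MeOH (0 °C) frees the phenol and gives 16.

**Further compounds**
F1 | step 9 | 1-(2-hydroxy-4,6-dimethoxy-3-prenylphenyl)ethanol | CC(O)c1c(O)c(CC=C(C)C)c(OC)cc1OC
F2 | step 9 | 2'-hydroxy-4',6'-dimethoxy-3'-prenylacetophenone | CC(=O)c1c(O)c(CC=C(C)C)c(OC)cc1OC
F3 | step 9 | 4',6'-dimethoxy-2'-(methoxymethoxy)-3'-prenylacetophenone | CC(=O)c1c(OCOC)c(CC=C(C)C)c(OC)cc1OC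
F4 | step 9 | 3-methoxy-4-(methoxymethoxy)benzaldehyde | COCOc1ccc(C=O)cc1OC
F5 | step 9 | (E)-3,4',6'-trimethoxy-4,2'-bis(methoxymethoxy)-3'-prenylchalcone | COCOc1ccc(/C=C/C(=O)c2c(OCOC)c(CC=C(C)C)c(OC)cc2OC)cc1OC
F6 | step 9 | (αR,βS)-3,4',6'-trimethoxy-4,2'-bis(methoxymethoxy)-3'-prenylchalcone epoxide | O=C(c1c(OCOC)c(CC=C(C)C)c(OC)cc1OC)[C@@H]2O[C@H]2c3ccc(OCOC)c(OC)c3
F7 | step 5 | 2-(isopropoxydimethylsilyl)-1-(2-hydroxy-4,6-dimethoxy-3-prenylphenyl)ethanol | CC(C)O[Si](C)(C)CC(O)c1c(O)c(CC=C(C)C)c(OC)cc1OC
F8 | step 5 | 1-(2-hydroxy-4,6-dimethoxy-3-prenylphenyl)ethane-1,2-diol | OCC(O)c1c(O)c(CC=C(C)C)c(OC)cc1OC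
F9 | step 8 | 1-[4,6-dimethoxy-3-prenyl-2-(trimethylsilyloxy)phenyl]-2-(trimethylsilyloxy)ethanone | C[Si](C)(C)OCC(=O)c1c(O[Si](C)(C)C)c(CC=C(C)C)c(OC)cc1OC
F10 | step 8 | 3-methoxy-4-(trimethylsilyloxy)benzaldehyde | COc1cc(C=O)ccc1O[Si](C)(C)C
F11 | step 8 | rac-6,8-dimethoxy-2-[3-methoxy-4-(trimethylsilyloxy)phenyl]-9-prenyl-4H-1,3-benzodioxepin-5-one | COc1cc(C2OCC(=O)c3c(OC)cc(OC)c(CC=C(C)C)c3O2)ccc1O[Si](C)(C)C
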